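**Assumption:** prenyl means 3-methylbut-2-en-1-yl, the chiral-pool acid is bought in ≥98% ee, and flavanone numbering (O1, C2 … C8a) is used for the target. The target is the (2S) enantiomer.

## Retrosynthetic overview

1. Target ⇐ its 7-O-TBS ether ⇐ (add back ethylene) a bicyclo[2.2.2]octadiene ⇐ intramolecular Diels–Alder of a 1-alkoxy-3-silyloxycyclohexa-1,3-diene whose alkoxy group is (S)-O–CH(Ph)–CH2–CO–C≡CH. One thermal operation closes ring C (cycloaddition) and unveils aromatic ring A (loss of C2H4).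
2. Ynone ⇐ morpholine amide + ethynylmagnesium bromide, made last because a β-oxy ynone does not survive base.
3. Silyloxydiene ⇐ 3-alkoxy-2-prenylcyclohex-2-enone by α′-prenylation, then α′-enolisation and O-silylation.
4. 3-Alkoxyenone ⇐ 2-prenylcyclohexane-1,3-dione + an (R)-β-hydroxy amide by Mitsunobu etherification; the inversion sets 2S.
5. Ring order: the dione ring is a bought, sacrificial scaffold (its CH2CH2 leaves as ethylene); rings C and A form together in the key step; ring B is bought as phenyl.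

## Route

Step 1
Reactants: 1 (R)-3-hydroxy-3-phenylpropanoic acid; 2 morpholine
Product: 3 (R)-3-hydroxy-1-(morpholin-4-yl)-3-phenylpropan-1-one
Conditions: DCC, HOBt, CH2Cl2, 0 °C → rt
Reagents that add atoms: none
Why: Carbodiimide/HOBt amide coupling acylates the amine chemoselectively over the free secondary alcohol without touching the stereocentre, and gives a tertiary amide whose α-CH2 (pKa ≈ 35) survives the later enolate steps yet can still be turned into a ynone.

Step 2
Reactants: 4 cyclohexane-1,3-dione; 5 1-bromo-3-methylbut-2-ene (prenyl bromide)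
Product: 6 2-(3-methylbut-2-en-1-yl)cyclohexane-1,3-dione
Conditions: KOH (1.0 equiv), H2O, 0 °C → rt
Reagents that add atoms: none
Why: C-alkylation of the stabilised 1,3-dione enolate by an allylic bromide in water, where hydrogen bonding to the enolate oxygen favours C- over O-alkylation (classical C-allylation of cyclohexane-1,3-dione).

Step 3
Reactants: 6 2-(3-methylbut-2-en-1-yl)cyclohexane-1,3-dione; 3 (R)-3-hydroxy-1-(morpholin-4-yl)-3-phenylpropan-1-one
Product: 7 3-{[(1S)-3-(morpholin-4-yl)-3-oxo-1-phenylpropyl]oxy}-2-(3-methylbut-2-en-1-yl)cyclohex-2-en-1-one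
Conditions: PPh3, DIAD, toluene, 0 °C → rt
Reagents that add atoms: none
Why: Mitsunobu etherification in which the acidic enol O–H of the symmetrical dione (pKa ≈ 5, only one vinylogous ester possible, C-alkylation blocked by the 2-prenyl group) displaces the oxyphosphonium of 3 by SN2 with inversion, so the (R)-carbinol becomes the (S)-configured O1–C2 bond of the target.

Step 4
Reactants: 7 3-{[(1S)-3-(morpholin-4-yl)-3-oxo-1-phenylpropyl]oxy}-2-(3-methylbut-2-en-1-yl)cyclohex-2-en-1-one; 5 1-bromo-3-methylbut-2-ene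
Product: 8 3-{[(1S)-3-(morpholin-4-yl)-3-oxo-1-phenylpropyl]oxy}-2,6-bis(3-methylbut-2-en-1-yl)cyclohex-2-en-1-one (mixture of C6 epimers)
Conditions: LDA (1.05 equiv), THF, −78 °C; then prenyl bromide, −78 → 0 °C
Reagents that add atoms: none
Why: Stork–Danheiser kinetic α′-deprotonation of the vinylogous ester gives the cross-conjugated dienolate, which is C-alkylated at C6 (the future C6 of the flavanone); one equivalent of base at −78 °C should not deprotonate the much less acidic amide, and the new C6 stereocentre is irrelevant because it becomes sp2 in step 5.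

Step 5
Reactants: 8 3-{[(1S)-3-(morpholin-4-yl)-3-oxo-1-phenylpropyl]oxy}-2,6-bis(3-methylbut-2-en-1-yl)cyclohex-2-en-1-one
Product: 9 4-[(3S)-3-({3-[(tert-butyldimethylsilyl)oxy]-2,4-bis(3-methylbut-2-en-1-yl)cyclohexa-1,3-dien-1-yl}oxy)-3-phenylpropanoyl]morpholine
Conditions: KHMDS, THF, −78 °C; then TBSCl, −78 °C → rt
Reagents that add atoms: tert-butyldimethylsilyl chloride (TBSCl), CC(C)(C)[Si](C)(C)Cl
Why: A second kinetic α′-enolisation with a hexamethyldisilazide base (too weak to deprotonate the amide) and O-silylation, as in the preparation of Danishefsky- and Rawal-type dienes, gives the 1-alkoxy-3-silyloxycyclohexa-1,3-diene and leaves the ether stereocentre untouched.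

Step 6
Reactants: 9 4-[(3S)-3-({3-[(tert-butyldimethylsilyl)oxy]-2,4-bis(3-methylbut-2-en-1-yl)cyclohexa-1,3-dien-1-yl}oxy)-3-phenylpropanoyl]morpholine; 10 ethynylmagnesium bromide
Product: 11 (5S)-5-({3-[(tert-butyldimethylsilyl)oxy]-2,4-bis(3-methylbut-2-en-1-yl)cyclohexa-1,3-dien-1-yl}oxy)-5-phenylpent-1-yn-3-one
Conditions: THF, 0 °C → rt; inverse quench into cold sat. aq NH4Cl, rapid extraction, crude used at once
Reagents that add atoms: none
Why: Acyl substitution of the morpholine amide (Weinreb-type ketone synthesis) stops at the tetrahedral magnesium hemiaminal, so the base-labile β-alkoxy ynone appears only in the cold, weakly acidic quench, where the released morpholine is protonated and cannot add to the ynone.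

Step 7
Reactants: 11 (5S)-5-({3-[(tert-butyldimethylsilyl)oxy]-2,4-bis(3-methylbut-2-en-1-yl)cyclohexa-1,3-dien-1-yl}oxy)-5-phenylpent-1-yn-3-one
Product: 14 (2S)-7-hydroxy-6,8-bis(3-methylbut-2-en-1-yl)-2-phenyl-2,3-dihydro-4H-chromen-4-one (target), via bicyclooctadiene cycloadduct 12 (not isolated), via flavanone TBS ether 13 (not isolated)
Conditions: toluene (0.01 M), BHT (cat.), sealed tube, 80 °C then 160 °C; then HF·pyridine, pyridine, THF, 0 °C
Reagents that add atoms: none
Why: Proposed new method: an intramolecular Diels–Alder reaction of the electron-rich diene with the tethered ynone (the nucleophilic prenyl-bearing terminus attacks the ynone β-carbon, the O-bearing terminus bonds to the α-carbon through a chromanone-shaped six-membered tether) closes ring C and gives a bicyclo[2.2.2]octadiene that loses ethylene by retro-Diels–Alder to unveil aromatic ring A with the tether oxygen necessarily retained, the closest known reaction type being the intermolecular Alder–Rickert resorcinol synthesis from 1-alkoxy-3-silyloxycyclohexa-1,3-dienes and acetylenic ketones or esters; the C2 stereocentre is carried through untouched and buffered HF·pyridine then removes the aryl silyl ether without base, which would racemise a flavanone.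

## Compound list

1 | (R)-3-hydroxy-3-phenylpropanoic acid | OC(=O)C[C@@H](O)c1ccccc1 | starting material
2 | morpholine | C1COCCN1 | starting material
3 | (R)-3-hydroxy-1-(morpholin-4-yl)-3-phenylpropan-1-one | O=C(C[C@@H](O)c1ccccc1)N1CCOCC1 | intermediate
4 | cyclohexane-1,3-dione | O=C1CCCC(=O)C1 | starting material
5 | 1-bromo-3-methylbut-2-ene (prenyl bromide) | CC(C)=CCBr | starting material
6 | 2-(3-methylbut-2-en-1-yl)cyclohexane-1,3-dione (reacts as its enol) | CC(C)=CCC1C(=O)CCCC1=O | intermediate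
7 | 3-{[(1S)-3-(morpholin-4-yl)-3-oxo-1-phenylpropyl]oxy}-2-(3-methylbut-2-en-1-yl)cyclohex-2-en-1-one | CC(C)=CCC1=C(O[C@H](c2ccccc2)CC(=O)N2CCOCC2)CCCC1=O | intermediate
8 | 3-{[(1S)-3-(morpholin-4-yl)-3-oxo-1-phenylpropyl]oxy}-2,6-bis(3-methylbut-2-en-1-yl)cyclohex-2-en-1-one, C6 epimers | O=C1C(CC=C(C)C)CCC(O[C@H](c2ccccc2)CC(=O)N2CCOCC2)=C1CC=C(C)C | intermediate
9 | 4-[(3S)-3-({3-[(tert-butyldimethylsilyl)oxy]-2,4-bis(3-methylbut-2-en-1-yl)cyclohexa-1,3-dien-1-yl}oxy)-3-phenylpropanoyl]morpholine | CC(C)=CCC1=C(O[Si](C)(C)C(C)(C)C)C(CC=C(C)C)=C(O[C@H](c2ccccc2)CC(=O)N2CCOCC2)CC1 | intermediate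
10 | ethynylmagnesium bromide | C#C[Mg]Br | starting material
11 | (5S)-5-({3-[(tert-butyldimethylsilyl)oxy]-2,4-bis(3-methylbut-2-en-1-yl)cyclohexa-1,3-dien-1-yl}oxy)-5-phenylpent-1-yn-3-one | CC(C)=CCC1=C(O[Si](C)(C)C(C)(C)C)C(CC=C(C)C)=C(O[C@H](c2ccccc2)CC(=O)C#C)CC1 | intermediate
12 | Diels–Alder adduct: bicyclo[2.2.2]octa-2,5-diene with the tether oxygen on one bridgehead (future C8a) and a prenyl group on the other (future C6), the (2S)-2-phenyl-4-oxo-oxane ring fused across the bridgehead–alkene bond, a TBSO/prenyl-substituted second alkene bridge and a CH2CH2 bridge; both bridgehead diastereomers | O1[C@H](c2ccccc2)CC(=O)C2=CC3(CC=C(C)C)CCC12C(CC=C(C)C)=C3O[Si](C)(C)C(C)(C)C | intermediate (not isolated)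
13 | (2S)-7-[(tert-butyldimethylsilyl)oxy]-6,8-bis(3-methylbut-2-en-1-yl)-2-phenyl-2,3-dihydro-4H-chromen-4-one | CC(C)=CCc1cc2c(c(CC=C(C)C)c1O[Si](C)(C)C(C)(C)C)O[C@H](c1ccccc1)CC2=O | intermediate (not isolated)
14 | (2S)-7-hydroxy-6,8-bis(3-methylbut-2-en-1-yl)-2-phenyl-2,3-dihydro-4H-chromen-4-one (7-hydroxy-6,8-diprenylflavanone) | CC(C)=CCc1cc2c(c(CC=C(C)C)c1O)O[C@H](c1ccccc1)CC2=O | target

## Step count and risks

Total steps: 7. Longest linear sequence: 6 (steps 1, 3, 4, 5, 6, 7 from acid 1; equally steps 2, 3, 4, 5, 6, 7 from dione 4).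

**Step 7 (the ring-forming cascade).** The tethered cycloaddition is untested. The diene can scramble by 1,5-hydrogen shifts before it cyclises, and the β-alkoxy ynone can eliminate on heating. The fallback sets out from 6 (using 3, 5 and 10 as well) and comes back at 14; it builds ring A by an intermolecular Alder–Rickert reaction and closes ring C separately. Dione 6 is O-silylated (TBSCl, imidazole) to 3-[(tert-butyldimethylsilyl)oxy]-2-(3-methylbut-2-en-1-yl)cyclohex-2-en-1-one F1. This is α′-prenylated (LDA, then 5) to 3-[(tert-butyldimethylsilyl)oxy]-2,6-bis(3-methylbut-2-en-1-yl)cyclohex-2-en-1-one F2 and enol-silylated (LDA, TBSCl) to 1,3-bis[(tert-butyldimethylsilyl)oxy]-2,4-bis(3-methylbut-2-en-1-yl)cyclohexa-1,3-diene F3. Separately, 3 is silylated to (R)-3-[(tert-butyldimethylsilyl)oxy]-1-(morpholin-4-yl)-3-phenylpropan-1-one F4 and treated with 10 to give (R)-5-[(tert-butyldimethylsilyl)oxy]-5-phenylpent-1-yn-3-one F5. Heating F3 with F5 in toluene gives the bicyclo[2.2.2]octadiene cycloadduct F6, which loses ethylene to (R)-1-{2,4-bis[(tert-butyldimethylsilyl)oxy]-3,5-bis(3-methylbut-2-en-1-yl)phenyl}-3-[(tert-butyldimethylsilyl)oxy]-3-phenylpropan-1-one F7. HF·pyridine gives (R)-1-[2,4-dihydroxy-3,5-bis(3-methylbut-2-en-1-yl)phenyl]-3-hydroxy-3-phenylpropan-1-one F8. An intramolecular Mitsunobu etherification (PPh3, DIAD, high dilution) by the 2-hydroxyl group, with inversion at the benzylic carbon, then gives 14.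

**Step 3 (Mitsunobu etherification).** The activated β-hydroxy amide can eliminate to the cinnamoyl amide, and a benzylic oxyphosphonium can lose some stereochemical integrity. The fallback sets out from 6 and comes back at 7; it forms the same C–O bond from the other side, with retention at the carbinol. Dione 6 is converted with oxalyl chloride and catalytic DMF into 3-chloro-2-(3-methylbut-2-en-1-yl)cyclohex-2-en-1-one F9. Purchased (S)-3-hydroxy-3-phenylpropanoic acid F10 is coupled with 2 as in step 1 to give (S)-3-hydroxy-1-(morpholin-4-yl)-3-phenylpropan-1-one F11. The sodium alkoxide of F11 (NaH, 0.95 equiv, THF, 0 °C) displaces chloride from F9 by addition–elimination, giving 7.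

**Step 6 (ynone formation next to the silyl dienol ether).** The silyl dienol ether may not survive the weakly acidic quench, and if the quench is not acidic enough the released morpholine adds to the terminal ynone. The fallback sets out from 9 and comes back at 11; it reaches the ynone by oxidation instead of acyl substitution, so no amine is present when the ynone forms. Amide 9 is reduced with Cp2Zr(H)Cl (THF, rt) to (3S)-3-({3-[(tert-butyldimethylsilyl)oxy]-2,4-bis(3-methylbut-2-en-1-yl)cyclohexa-1,3-dien-1-yl}oxy)-3-phenylpropanal F12. Addition of 10 at −78 °C gives (5S)-5-({3-[(tert-butyldimethylsilyl)oxy]-2,4-bis(3-methylbut-2-en-1-yl)cyclohexa-1,3-dien-1-yl}oxy)-5-phenylpent-1-yn-3-ol F13 as a mixture of C3 epimers. Buffered Dess–Martin oxidation (NaHCO3, CH2Cl2, 0 °C) then gives 11.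

## Further compounds

F1 | step 7 | 3-[(tert-butyldimethylsilyl)oxy]-2-(3-methylbut-2-en-1-yl)cyclohex-2-en-1-one | CC(C)=CCC1=C(O[Si](C)(C)C(C)(C)C)CCCC1=O
F2 | step 7 | 3-[(tert-butyldimethylsilyl)oxy]-2,6-bis(3-methylbut-2-en-1-yl)cyclohex-2-en-1-one (racemic) | O=C1C(CC=C(C)C)CCC(O[Si](C)(C)C(C)(C)C)=C1CC=C(C)C
F3 | step 7 | 1,3-bis[(tert-butyldimethylsilyl)oxy]-2,4-bis(3-methylbut-2-en-1-yl)cyclohexa-1,3-diene | CC(C)=CCC1=C(O[Si](C)(C)C(C)(C)C)C(CC=C(C)C)=C(O[Si](C)(C)C(C)(C)C)CC1
F4 | step 7 | (R)-3-[(tert-butyldimethylsilyl)oxy]-1-(morpholin-4-yl)-3-phenylpropan-1-one | O=C(C[C@@H](O[Si](C)(C)C(C)(C)C)c1ccccc1)N1CCOCC1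
F5 | step 7 | (R)-5-[(tert-butyldimethylsilyl)oxy]-5-phenylpent-1-yn-3-one | C#CC(=O)C[C@@H](O[Si](C)(C)C(C)(C)C)c1ccccc1
F6 | step 7 | bicyclo[2.2.2]octadiene cycloadduct of F3 and F5 (not isolated) | CC(C)=CCC1=C(O[Si](C)(C)C(C)(C)C)C2(CC=C(C)C)CCC1(O[Si](C)(C)C(C)(C)C)C(C(=O)C[C@@H](O[Si](C)(C)C(C)(C)C)c1ccccc1)=C2
F7 | step 7 | (R)-1-{2,4-bis[(tert-butyldimethylsilyl)oxy]-3,5-bis(3-methylbut-2-en-1-yl)phenyl}-3-[(tert-butyldimethylsilyl)oxy]-3-phenylpropan-1-one | CC(C)=CCc1cc(C(=O)C[C@@H](O[Si](C)(C)C(C)(C)C)c2ccccc2)c(O[Si](C)(C)C(C)(C)C)c(CC=C(C)C)c1O[Si](C)(C)C(C)(C)C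
F8 | step 7 | (R)-1-[2,4-dihydroxy-3,5-bis(3-methylbut-2-en-1-yl)phenyl]-3-hydroxy-3-phenylpropan-1-one | CC(C)=CCc1cc(C(=O)C[C@@H](O)c2ccccc2)c(O)c(CC=C(C)C)c1O
F9 | step 3 | 3-chloro-2-(3-methylbut-2-en-1-yl)cyclohex-2-en-1-one | CC(C)=CCC1=C(Cl)CCCC1=O
F10 | step 3 | (S)-3-hydroxy-3-phenylpropanoic acid (purchased for the fallback) | OC(=O)C[C@H](O)c1ccccc1
F11 | step 3 | (S)-3-hydroxy-1-(morpholin-4-yl)-3-phenylpropan-1-one | O=C(C[C@H](O)c1ccccc1)N1CCOCC1
F12 | step 6 | (3S)-3-({3-[(tert-butyldimethylsilyl)oxy]-2,4-bis(3-methylbut-2-en-1-yl)cyclohexa-1,3-dien-1-yl}oxy)-3-phenylpropanal | CC(C)=CCC1=C(O[Si](C)(C)C(C)(C)C)C(CC=C(C)C)=C(O[C@H](c2ccccc2)CC=O)CC1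
F13 | step 6 | (5S)-5-({3-[(tert-butyldimethylsilyl)oxy]-2,4-bis(3-methylbut-2-en-1-yl)cyclohexa-1,3-dien-1-yl}oxy)-5-phenylpent-1-yn-3-ol (C3 epimers) | CC(C)=CCC1=C(O[Si](C)(C)C(C)(C)C)C(CC=C(C)C)=C(O[C@H](c2ccccc2)CC(O)C#C)CC1
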